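A leftover starts this: the delta flask, which is the flask asked about, holds on average 33.2% of its starting material, about a third, from 8.00 h to 96.0 h, with 65.4% product beside it. I want to know whether that is an equilibrium or a stop.

in all of them: protic impurity 0.0196 M; free catalyst 0.81 mol%
- delta: starting material 0.98 M; the very flask that is asked about, followed so far
- beta: starting material 0.49 M; run made earlier
- flask: starting material 0.98 M; time 5.0 d

| run | time / h | product / % | starting material / % |
|---|---|---|---|
| delta | 8.00 | 66 | 32 |
| delta | 15.0 | 64 | 32 |
| delta | 25.0 | 69 | 34 |
| delta | 48.0 | 65 | 36 |
| delta | 96.0 | 63 | 32 |
| beta | 1.33 | 22 | 80 |
| beta | 2.50 | 27 | 69 |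
| beta | 4.00 | 37 | 59 |
| beta | 5.00 | 32 | 58 |
| beta | 6.00 | 38 | 55 |

(standard deviation of a reading: 2 percentage points)

- spring: at 5.0 d take out 90% of the product then present, then wait 10 d
- autumn: at 5.0 d add free catalyst, 50.0% of the amount charged, then wait 10 d
- noon: change nothing and wait 10 d more
- midnight: at 5.0 d add starting material, 50.0% of the amount charged, then wait 10 d

- product that was removed still counts
- additions bring no volume worth counting

* product, in percent of the starting material first charged, at 5.0 d
* which option adds most product ("none" when 2 percentage points or less is all one gets) (spring / autumn / noon / midnight / none)
* product present, with what was taken out counted in, in percent of the starting material first charged, after autumn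
* product present, with what was taken out counted in, in percent of the starting material first charged, after midnight

I build the flask up one process at a time. First comes the main step by itself. With A for starting material and C for free catalyst, I write the rate as k[C][A], pseudo-first-order with k′ = k[C]. The first beta reading gives k′ = 0.168 h⁻¹. The delta flask has twice that catalyst concentration, so it should hold 6.83% at 8.00 h, well below the reading of 32%.

Second comes the protic impurity. The delta balance falls short by 1.4 percentage points, close to the impurity's 2.00% of the charge, so I let it take starting material one for one.

Third, free catalyst dies with a lifetime τ. Then ln([A] at the start / [A] at the end) climbs to k′τ and stops. I call that limit the catalyst budget B, and at fixed τ it grows in proportion to catalyst concentration. The delta flask gives B = 1.08, so τ reads about 3.23 h.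

The beta flask has half that catalyst concentration, so half the budget, and should stop near 55.9%. Its readings from 4.00 h to 6.00 h average 57.3%. First order each way towards the delta level, drawn through the first beta reading, puts the beta flask at 46.6% at 6.00 h, lower than the reading of 55%, so I read a stop of the catalyst, kinetic rather than thermodynamic control.

My reckoning follows. At 5.0 d, far beyond τ, I put product at 65.4%. Spring, noon and midnight add no catalyst, so they add no budget and I expect them to gain nothing. Autumn adds 50.0% of the catalyst charge, so B × 50.0% of new budget. I assume the impurity is used up by then and the new catalyst lives as the old did. That turns 14 points more into product, for 79.4%.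

The forecast differs: 66% now, 67% after autumn, 66% after midnight, best option none, holding that “Fresh catalyst is soon killed by leftover impurity”.

The flask gives 67.0% now, 80.6% after autumn and 67.0% after midnight, and the best option is autumn, with 14 points gained. At 120 h it holds free catalyst 0%, spent catalyst 100% and protic impurity 0%, with 31.0% of the starting material left.

    starting material + free catalyst ⇌ catalyst intermediate (K = 0.340 M⁻¹, k = 3.40 M⁻¹ min⁻¹)
    catalyst intermediate → free catalyst + product (k = 4.00 min⁻¹)
    free catalyst → spent catalyst (k = 0.00670 min⁻¹)
    starting material + protic impurity → quenched substrate (k = 0.110 M⁻¹ min⁻¹)

From these end values the budget of this flask reads 1.15, and 50.0% of it on 31.0% gives 14 points.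

For a neighbour flask with 2 mol% free catalyst, the budget is 2.67, which reckons 91.2% product. The computed neighbour gives 92.3%.

The numbers in the tables come from a simulation with made-up constants; the scatter is artificial.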